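**Retrosynthetic overview**
1. Target 16 ⇐ tert-butyl ester 15 (acidolysis) ⇐ (R)-4-hydroxy-4-alkylcyclopent-2-enone 11, by one-flask dianion C5-alkylation with (Z)-pentenyl bromide and O-acetylation.
2. The only ring (the cyclopentenone) is formed once, by intramolecular aldol condensation (C2=C3) of 1,4-keto-aldehyde 10.
3. Key C–C bond C1–C5: an acetyl anion equivalent (2-lithio-2-methyl-1,3-dithiane) attacks the CH2 of unprotected epoxy alcohol 5; acyl carbon and epoxide carbon are both natively electrophilic.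
4. The C4 carbinol centre comes from Sharpless epoxidation of 2-alkylallyl alcohol 4 and its C–O bond is never broken afterwards; C5 is set by alkylation anti to the chain.
5. Alcohol 4 comes from Negishi coupling of the zinc reagent of tert-butyl 8-bromooctanoate with 2-bromoallyl alcohol.

Assumption: ring atoms are C1 (C=O), C2=C3, C4 (quaternary C–OAc), C5 (CH–pentenyl); the SMILES is read as (4S,5S), acetoxy and pentenyl cis, the two carbon chains trans.

**Step 1**
Reactants: 1 tert-butyl 8-bromooctanoate; 2 2-bromoprop-2-en-1-ol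
Product: 4 tert-butyl 9-(hydroxymethyl)dec-9-enoate, via alkylzinc bromide 3 (not isolated)
Conditions: Zn dust, LiCl, THF, 50 °C; then 2 (0.6 equiv), Pd(OAc)2 (2 mol%), SPhos (4 mol%), THF, 25 °C
Reagents that add atoms: none
Why: Zinc insertion into the primary bromide tolerates the tert-butyl ester, and the alkylzinc couples with the alkenyl bromide (Negishi cross-coupling) faster than the free hydroxyl protonates it; no stereocentre is formed.

**Step 2**
Reactants: 4 tert-butyl 9-(hydroxymethyl)dec-9-enoate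
Product: 5 tert-butyl 8-[(2S)-2-(hydroxymethyl)oxiran-2-yl]octanoate
Conditions: Ti(OiPr)4 (10 mol%), L-(+)-diethyl tartrate (12 mol%), tBuOOH, 4 Å molecular sieves, CH2Cl2, −20 °C
Reagents that add atoms: tert-butyl hydroperoxide, `CC(C)(C)OO`
Why: Sharpless asymmetric epoxidation of a 2-substituted allylic alcohol; L-(+)-tartrate delivers oxygen to the face that gives the (S)-epoxy alcohol (typically 90–95% ee), which fixes the future C4 centre.

**Step 3**
Reactants: 5 tert-butyl 8-[(2S)-2-(hydroxymethyl)oxiran-2-yl]octanoate; 6 2-methyl-1,3-dithiane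
Product: 8 tert-butyl (9R)-9-hydroxy-9-(hydroxymethyl)-10-(2-methyl-1,3-dithian-2-yl)decanoate, via lithiodithiane 7 (not isolated)
Conditions: 6 (3 equiv), nBuLi (3 equiv), THF, −25 °C; then 5, DMPU, −25 to 20 °C; H2O work-up
Reagents that add atoms: none
Why: Corey–Seebach acyl anion opening of the epoxide at its unsubstituted CH2 by SN2 attack; the C–O bond at the quaternary centre is untouched so configuration is kept, and the free lithium alkoxide is tolerated because Payne rearrangement of a 2-substituted glycidol regenerates the same enantiomer.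

**Step 4**
Reactants: 8 tert-butyl (9R)-9-hydroxy-9-(hydroxymethyl)-10-(2-methyl-1,3-dithian-2-yl)decanoate
Product: 9 tert-butyl (9R)-9-formyl-9-hydroxy-10-(2-methyl-1,3-dithian-2-yl)decanoate
Conditions: SO3·pyridine, DMSO, iPr2NEt, CH2Cl2, 0 °C
Reagents that add atoms: none
Why: Parikh–Doering oxidation converts only the primary hydroxyl (the tertiary one cannot be oxidised) and leaves the dithiane sulfur and the stereocentre untouched.

**Step 5**
Reactants: 9 tert-butyl (9R)-9-formyl-9-hydroxy-10-(2-methyl-1,3-dithian-2-yl)decanoate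
Product: 11 tert-butyl 8-[(1R)-1-hydroxy-4-oxocyclopent-2-en-1-yl]octanoate, via keto-aldehyde 10 (not isolated)
Conditions: MeI, CaCO3, MeCN/H2O, 40 °C; then piperidine, AcOH (20 mol% each), toluene, 40 °C
Reagents that add atoms: water, `O`
Why: Alkylative dithiane hydrolysis unmasks the methyl ketone, and the 1,4-keto-aldehyde closes by amine-catalysed intramolecular aldol condensation (methyl carbon onto the non-enolisable aldehyde, water lost on the new secondary carbinol side), so the tertiary C–O bond and its configuration survive.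

**Step 6**
Reactants: 11 tert-butyl 8-[(1R)-1-hydroxy-4-oxocyclopent-2-en-1-yl]octanoate; 12 (2Z)-1-bromopent-2-ene
Product: 15 tert-butyl 8-[(1S,5S)-1-acetoxy-4-oxo-5-[(2Z)-pent-2-en-1-yl]cyclopent-2-en-1-yl]octanoate, via dianion 13 (not isolated), via lithium alkoxide 14 (not isolated)
Conditions: LiN(iPr)2 (2.2 equiv), THF, −78 °C; 12, DMPU, −78 to −40 °C; then Ac2O (3 equiv), −40 to 0 °C; NH4Cl quench
Reagents that add atoms: acetic anhydride, `CC(=O)OC(C)=O`
Why: Alkoxide–enolate dianion alkylation (Fráter–Seebach type) brings the allylic bromide onto C5 anti to the C4 alkyl chain, setting (5S) with pentenyl cis to oxygen (also the more stable trans-dialkyl isomer), and the remaining tertiary lithium alkoxide is O-acetylated in the same flask.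

**Step 7**
Reactants: 15 tert-butyl 8-[(1S,5S)-1-acetoxy-4-oxo-5-[(2Z)-pent-2-en-1-yl]cyclopent-2-en-1-yl]octanoate
Product: 16 8-[(1S,5S)-1-acetoxy-4-oxo-5-[(2Z)-pent-2-en-1-yl]cyclopent-2-en-1-yl]octanoic acid (CNP0348716.1)
Conditions: CF3CO2H, CH2Cl2, 0 to 20 °C
Reagents that add atoms: none
Why: Acidolysis of the tert-butyl ester (E1 loss of isobutene) frees the acid; the tertiary allylic acetate resists ionisation because the 4-oxocyclopentenyl cation is antiaromatic and carbonyl-destabilised, and no stereocentre is touched.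

**Compound list**
1 | tert-butyl 8-bromooctanoate | `CC(C)(C)OC(=O)CCCCCCCBr` | starting material
2 | 2-bromoprop-2-en-1-ol | `OCC(Br)=C` | starting material
3 | (8-tert-butoxy-8-oxooctyl)zinc bromide | `CC(C)(C)OC(=O)CCCCCCC[Zn]Br` | intermediate
4 | tert-butyl 9-(hydroxymethyl)dec-9-enoate | `CC(C)(C)OC(=O)CCCCCCCC(=C)CO` | intermediate
5 | tert-butyl 8-[(2S)-2-(hydroxymethyl)oxiran-2-yl]octanoate | `CC(C)(C)OC(=O)CCCCCCC[C@]1(CO)CO1` | intermediate
6 | 2-methyl-1,3-dithiane | `CC1SCCCS1` | starting material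
7 | 2-lithio-2-methyl-1,3-dithiane | `[Li]C1(C)SCCCS1` | intermediate
8 | tert-butyl (9R)-9-hydroxy-9-(hydroxymethyl)-10-(2-methyl-1,3-dithian-2-yl)decanoate | `CC(C)(C)OC(=O)CCCCCCC[C@](O)(CO)CC1(C)SCCCS1` | intermediate
9 | tert-butyl (9R)-9-formyl-9-hydroxy-10-(2-methyl-1,3-dithian-2-yl)decanoate | `CC(C)(C)OC(=O)CCCCCCC[C@](O)(C=O)CC1(C)SCCCS1` | intermediate
10 | tert-butyl (9R)-9-formyl-9-hydroxy-11-oxododecanoate | `CC(C)(C)OC(=O)CCCCCCC[C@](O)(C=O)CC(C)=O` | intermediate
11 | tert-butyl 8-[(1R)-1-hydroxy-4-oxocyclopent-2-en-1-yl]octanoate | `CC(C)(C)OC(=O)CCCCCCC[C@]1(O)C=CC(=O)C1` | intermediate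
12 | (2Z)-1-bromopent-2-ene | `CC/C=C\CBr` | starting material
13 | dilithium alkoxide–enolate (dianion) of 11, enolate at C5, carbinol centre unchanged | `CC(C)(C)OC(=O)CCCCCCC[C@]1([O-])C=CC([O-])=C1.[Li+].[Li+]` | intermediate
14 | lithium alkoxide of tert-butyl 8-[(1S,5S)-1-hydroxy-4-oxo-5-[(2Z)-pent-2-en-1-yl]cyclopent-2-en-1-yl]octanoate | `CC/C=C\C[C@@H]1C(=O)C=C[C@]1(CCCCCCCC(=O)OC(C)(C)C)[O-].[Li+]` | intermediate
15 | tert-butyl 8-[(1S,5S)-1-acetoxy-4-oxo-5-[(2Z)-pent-2-en-1-yl]cyclopent-2-en-1-yl]octanoate | `CC/C=C\C[C@@H]1C(=O)C=C[C@]1(CCCCCCCC(=O)OC(C)(C)C)OC(C)=O` | intermediate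
16 | 8-[(1S,5S)-1-acetoxy-4-oxo-5-[(2Z)-pent-2-en-1-yl]cyclopent-2-en-1-yl]octanoic acid | `CC/C=C\C[C@@H]1C(=O)C=C[C@]1(CCCCCCCC(=O)O)OC(C)=O` | target

**Step count and risks**
Total steps: 7. Longest linear sequence: 7 (1 → 16).

Most likely to fail, first: step 3. The dithiane anion must open a hindered 2,2-disubstituted epoxide that carries a free alkoxide, and it may react sluggishly or enolise the ester. Fallback: set out from 5 and use a latent acetyl anion of another kind. Isopropenylmagnesium bromide with catalytic CuI in THF at −30 °C opens the epoxide at CH2 to give tert-butyl (9R)-9-hydroxy-9-(hydroxymethyl)-11-methyldodec-11-enoate F1. Oxidation with SO3·pyridine/DMSO gives tert-butyl (9R)-9-formyl-9-hydroxy-11-methyldodec-11-enoate F2. Ozonolysis (O3, CH2Cl2, −78 °C; Me2S) of its only alkene delivers keto-aldehyde 10, where the route is rejoined for the amine-catalysed closure to 11.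

Second: step 5. The one-flask unmasking and condensation could lose the tertiary instead of the secondary hydroxyl, form a furan, or suffer an α-ketol shift. Fallback: from 9, unmask to 10 as before but stop at the aldol stage with K2CO3 in MeOH at 0 °C, giving tert-butyl 8-[(1R)-1,2-dihydroxy-4-oxocyclopentyl]octanoate F3 (C2 epimers). Acetylate only the secondary hydroxyl (Ac2O, pyridine, 0 °C) to tert-butyl 8-[(1R)-2-acetoxy-1-hydroxy-4-oxocyclopentyl]octanoate F4. DBU in CH2Cl2 at 0 °C then removes acetic acid by E1cB across C2–C3 only and returns to 11.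

Third: step 6. Risks are dialkylation, the wrong C5 epimer, and base-induced loss of the new acetate. Fallback: from 11, alkylate the dianion with 1-bromopent-2-yne, which is smaller and more reactive and has no alkene geometry at stake. Isolate tert-butyl 8-[(1S,5S)-1-hydroxy-4-oxo-5-(pent-2-yn-1-yl)cyclopent-2-en-1-yl]octanoate F5, removing any minor C5 epimer by chromatography. Acetylate the tertiary alcohol under acid catalysis (Ac2O, Sc(OTf)3, MeCN, −20 °C) to tert-butyl 8-[(1S,5S)-1-acetoxy-4-oxo-5-(pent-2-yn-1-yl)cyclopent-2-en-1-yl]octanoate F6. Semi-hydrogenation (H2, Pd/CaCO3 poisoned with Pb(OAc)2, quinoline, EtOAc) gives the (Z)-alkene and rejoins the route at 15.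

**Further compounds**
F1 | step 3 | tert-butyl (9R)-9-hydroxy-9-(hydroxymethyl)-11-methyldodec-11-enoate | `CC(C)(C)OC(=O)CCCCCCC[C@](O)(CO)CC(C)=C`
F2 | step 3 | tert-butyl (9R)-9-formyl-9-hydroxy-11-methyldodec-11-enoate | `CC(C)(C)OC(=O)CCCCCCC[C@](O)(C=O)CC(C)=C`
F3 | step 5 | tert-butyl 8-[(1R)-1,2-dihydroxy-4-oxocyclopentyl]octanoate (C2 epimers) | `CC(C)(C)OC(=O)CCCCCCC[C@]1(O)C(O)CC(=O)C1`
F4 | step 5 | tert-butyl 8-[(1R)-2-acetoxy-1-hydroxy-4-oxocyclopentyl]octanoate (C2 epimers) | `CC(C)(C)OC(=O)CCCCCCC[C@]1(O)C(OC(C)=O)CC(=O)C1`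
F5 | step 6 | tert-butyl 8-[(1S,5S)-1-hydroxy-4-oxo-5-(pent-2-yn-1-yl)cyclopent-2-en-1-yl]octanoate | `CCC#CC[C@@H]1C(=O)C=C[C@]1(CCCCCCCC(=O)OC(C)(C)C)O`
F6 | step 6 | tert-butyl 8-[(1S,5S)-1-acetoxy-4-oxo-5-(pent-2-yn-1-yl)cyclopent-2-en-1-yl]octanoate | `CCC#CC[C@@H]1C(=O)C=C[C@]1(CCCCCCCC(=O)OC(C)(C)C)OC(C)=O`
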